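The runs were generated by integration for substances that don't exist.

I had to decide whether the next run was worth the trouble of Saturday's temperature change, or whether plain Sunday's or cold Thursday's would do for holding open intermediate at the end.

| flask | starting material | capture agent | gas | temperature | remark | time |
|---|---|---|---|---|---|---|
| theta | 1.5 M | 0.060 M | 95 mM (held) | 115 °C | run made earlier |  |
| Saturday's | 1.5 M | 0.0300 M | 95 mM (held) |  | at 90 °C until 15 min, from then on at 115 °C | 30 min |
| Sunday's | 1.5 M | 0.0300 M | 95 mM (held) | 115 °C |  | 30 min |
| Thursday's | 1.5 M | 0.0300 M | 95 mM (held) | 90 °C |  | 30 min |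

- theta (time / min: open intermediate / %, target / %): 0.667: 8.3, 2.0; 1.00: 11.4, 3.4; 1.50: 15.5, 7.6; 2.50: 20.6, 15.5; 4.00: 22.7, 25.6; 6.00: 26.3, 37.3; 10.0: 28.4, 45.1

(readings scatter by 0.5 percentage points)

- at the start none of the gas is in solution
- the earlier runs do not show what temperature does; that part of a forecast is a guess
- no earlier run changes the charge of capture agent; that part of a forecast is a guess

1. the flask with the highest amount of open intermediate, in percent of the starting material charged ("all alike" if they lie within 1.5 percentage points) (Saturday's / Sunday's / Thursday's / all alike)
2. final open intermediate, as a percentage of the starting material charged, in Saturday's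
3. final open intermediate, as a percentage of the starting material charged, in Sunday's
4. final open intermediate, as a percentage of the starting material charged, in Thursday's

I decided by counting lifetimes of the starting material. At 6.00 min of the theta run the two read species together made 63.6 %; I assumed the rest was still starting material, and so took it to have gone at a first-order rate of 0.168 min⁻¹, and a flask's lifetimes are that rate times its time. The last two readings of open intermediate in the theta run, 26.3 % and 28.4 %, stand at 1.01 and 1.68 lifetimes, a climb of 2.1 percentage points, and I assumed a level from there on.

Sunday's gets 5.05 lifetimes. The theta run shows nothing on temperature, so I guessed 5 times slower at 90 °C, which gives Saturday's 3.03 and Thursday's 1.01. I took halving the capture agent to change nothing, also a guess. Saturday's and Sunday's both count more lifetimes than the last reading of the theta run, so I put both near 28.4 %, and Thursday's, with about as many as the theta run at 6.00 min, near 26.3 %. By this count the temperature change bought nothing, and I dropped it.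

The forecast gave Saturday's as highest, with 36 %, 34 % and 25 % for Saturday's, Sunday's and Thursday's, reading the late slowing of the theta run as the “capture agent being used up by incoming gas”.

The flasks gave 27.2 % in Saturday's, 27.1 % in Sunday's and 30.4 % in Thursday's, so Thursday's stood higher than the other two.

    starting material + coupling partner → open intermediate + by-product (k = 0.0132 M⁻¹ s⁻¹, Ea = 83.0 kJ mol⁻¹)
    open intermediate ⇌ target (K = 1.90, k = 0.00114 s⁻¹, Ea = 107 kJ mol⁻¹, ΔH = −4.00 kJ mol⁻¹)
    open intermediate ⇌ isomer of the product (K = 2.00, k = 4.42 × 10⁻⁴ s⁻¹, Ea = 107 kJ mol⁻¹, ΔH = −38.0 kJ mol⁻¹)
    open intermediate + capture agent → trapped intermediate (k = 3.41 × 10⁻⁴ M⁻¹ s⁻¹, Ea = 64.0 kJ mol⁻¹)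
    starting material → decomposition product (k = 4.22 × 10⁻⁷ s⁻¹, Ea = 127 kJ mol⁻¹)
    gas ⇌ coupling partner, rate k6*(csat - [coupling partner]) (kL = 0.0904 s⁻¹)
    (constants at 90 °C)

In Sunday's the coupling had left 0.511 % of the starting material by 15.0 min, and open intermediate stood at 27.3 % beside target and isomer of the product, as it still did at 30.0 min. In Thursday's the coupling was still running at 30.0 min with 13 % of the starting material left, which is 2.04 lifetimes against my guessed 1.01, on average a rate of 0.0685 min⁻¹, 2.45 times below the one I had read from the theta run. That rate leaves 57.8 % after 8.00 min on the cold stretch of Saturday's, and that flask, stopped then, held 60.5 %.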